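The disconnection is the C10'=C11' alkene: its C9' and hydroxymethyl carbon are cis, so it can be made as the endocyclic alkene of a six-membered sultone (ring atoms O, S, C9', C10', C11', CH2O). Ring-closing metathesis of allylsulfonate 11, the ester of the (R)-2-methylene-1,3-diol mono-silyl ether 9, sets position and geometry of this trisubstituted alkene in one operation. Because the allylic C–O bond of the sultone would be reduced before its C–S bond, sulfur is removed by β-elimination instead: carbenoid methylenation at C9' gives a dienol, whose terminal alkene is hydroborated and coupled with vinyl iodide 29 to form C7'–C8'. Desilylation and oxidation of the dimethoxyarene complete the quinone.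

Key step: step 8

Remark: side-chain atoms are numbered C1' (ring-bound CH2) to C15'; TBS = tert-butyldimethylsilyl, PMB = 4-methoxybenzyl; because C12' outranks the CH2O carbon, the C10'=C11' alkene with C9' and CH2O cis carries the label E in all open-chain compounds.

Step 1
Reactants: 1 2-methylidenepropane-1,3-diol
Product: 3 2-[(PMB-oxy)methyl]prop-2-en-1-ol, via monosodium alkoxide 2 (not isolated)
Conditions: NaH (1.0 equiv), THF, 0 °C; PMBCl, Bu4NI (cat.), 0 °C → rt
Reagents that add atoms: 4-methoxybenzyl chloride, COc1ccc(CCl)cc1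
Why: Williamson etherification of the monoalkoxide of a symmetrical diol should give mainly the mono-ether, which makes the two CH2OH groups different.

Step 2
Reactants: 3 2-[(PMB-oxy)methyl]prop-2-en-1-ol
Product: 4 2-[(PMB-oxy)methyl]prop-2-enal
Conditions: MnO2 (excess), CH2Cl2, rt
Reagents that add atoms: none
Why: MnO2 oxidation of the allylic alcohol stops at the enal and leaves the PMB ether and the 1,1-disubstituted alkene untouched.

Step 3
Reactants: 4 2-[(PMB-oxy)methyl]prop-2-enal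
Product: 6 (3R)-2-[(PMB-oxy)methyl]hexa-1,5-dien-3-ol, via borinate ester 5 (not isolated)
Conditions: (+)-Ipc2B(allyl) (1 M in pentane), Et2O, −78 °C; then NaOH, H2O2, 0 °C → rt
Reagents that add atoms: (+)-B-allyldiisopinocampheylborane, C=CCB([C@H]1C[C@H]2C[C@@H]([C@@H]1C)C2(C)C)[C@H]1C[C@H]2C[C@@H]([C@@H]1C)C2(C)C
Why: Brown allylboration through a chair-like six-membered transition state, in which the (+)-Ipc2B reagent (from (−)-α-pinene) should deliver allyl to the Re face of the enal and so set the carbinol carbon (the future C12') as R.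

Step 4
Reactants: 6 (3R)-2-[(PMB-oxy)methyl]hexa-1,5-dien-3-ol
Product: 7 (3R)-2-[(PMB-oxy)methyl]-6-methylhepta-1,5-dien-3-ol
Conditions: Grubbs II (3 mol %), 2-methylbut-2-ene/CH2Cl2, 40 °C
Reagents that add atoms: 2-methylbut-2-ene, CC=C(C)C
Why: Olefin cross-metathesis with 2-methylbut-2-ene turns the monosubstituted vinyl group into the isopropylidene terminus, while the hindered 1,1-disubstituted alkene should stay inert.

Step 5
Reactants: 7 (3R)-2-[(PMB-oxy)methyl]-6-methylhepta-1,5-dien-3-ol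
Product: 8 tert-butyl{[(3R)-2-[(PMB-oxy)methyl]-6-methylhepta-1,5-dien-3-yl]oxy}dimethylsilane
Conditions: TBSOTf, 2,6-lutidine, CH2Cl2, −78 → 0 °C
Reagents that add atoms: tert-butyldimethylsilyl triflate, CC(C)(C)[Si](C)(C)OS(=O)(=O)C(F)(F)F
Why: Silylation of the hindered secondary allylic alcohol with the silyl triflate and a non-nucleophilic base protects C12'–OH without touching the stereocenter.

Step 6
Reactants: 8 tert-butyl{[(3R)-2-[(PMB-oxy)methyl]-6-methylhepta-1,5-dien-3-yl]oxy}dimethylsilane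
Product: 9 (3R)-3-(TBS-oxy)-6-methyl-2-methylidenehept-5-en-1-ol
Conditions: DDQ, CH2Cl2/pH 7 buffer, 0 °C
Reagents that add atoms: none
Why: Oxidative PMB ether cleavage with DDQ (benzylic hydride abstraction, then hydrolysis) is orthogonal to the silyl ether and the isolated alkenes and frees only the primary alcohol.

Step 7
Reactants: 9 (3R)-3-(TBS-oxy)-6-methyl-2-methylidenehept-5-en-1-ol; 10 prop-2-ene-1-sulfonyl chloride
Product: 11 (3R)-3-(TBS-oxy)-6-methyl-2-methylidenehept-5-en-1-yl prop-2-ene-1-sulfonate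
Conditions: Et3N, THF, −40 → 0 °C
Reagents that add atoms: none
Why: O-Sulfonylation of the primary allylic alcohol with the sulfonyl chloride and an amine base at low temperature should give the allylsulfonate without migration of the allyl double bond.

Step 8
Reactants: 11 (3R)-3-(TBS-oxy)-6-methyl-2-methylidenehept-5-en-1-yl prop-2-ene-1-sulfonate
Product: 12 5-[(1R)-1-(TBS-oxy)-4-methylpent-3-en-1-yl]-3,6-dihydro-1,2-oxathiine 2,2-dioxide
Conditions: Grubbs II (5 mol %), CH2Cl2 (0.005 M), 40 °C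
Reagents that add atoms: none
Why: Ring-closing olefin metathesis: the ruthenium carbene exchanges onto the unhindered monosubstituted allyl terminus, the new alkylidene adds [2+2] to the 1,1-disubstituted C11' methylidene, and the metallacyclobutane cycloreverts to form C10'=C11' with loss of ethene. The closest known reaction is the ring-closing metathesis of allylsulfonates of allylic alcohols to 3,6-dihydro-1,2-oxathiine 2,2-dioxides. The one ring closed is the six-membered sultone (O, S, C9', C10', C11', CH2O), closed at the C10'=C11' bond as an endocyclic trisubstituted alkene. No stereocenter is formed and C12' is a spectator. The step needs site selectivity among three alkenes and control of alkene geometry: only the allyl/methylidene pair gives a six-membered ring (the trisubstituted prenyl alkene would need a nine-membered ring or a cyclobutene), and a six-membered ring can hold only the alkene in which C9' and the CH2O carbon are cis, which is the 10'E geometry of the target.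

Step 9
Reactants: 12 5-[(1R)-1-(TBS-oxy)-4-methylpent-3-en-1-yl]-3,6-dihydro-1,2-oxathiine 2,2-dioxide
Product: 15 (2E)-2-[(1R)-1-(TBS-oxy)-4-methylpent-3-en-1-yl]penta-2,4-dien-1-ol, via lithiated sultone 13 (not isolated), via magnesiomethyl sultone 14 (not isolated)
Conditions: n-BuLi, THF, −78 °C; add to ICH2MgCl (from CH2I2, i-PrMgCl, THF, −78 °C); −78 °C → rt; aq. NH4Cl
Reagents that add atoms: chloro(iodomethyl)magnesium, Cl[Mg]CI
Why: Julia-type desulfonylative methylenation: the C9' α-sulfonyl carbanion displaces iodide from the magnesium carbenoid and the β-magnesio sulfonate eliminates, so that C9' becomes the vinyl carbon of C9'=C8'H2, sulfur leaves as an alkyl sulfite that loses SO2, the oxygen stays on the hydroxymethyl carbon and the ring-set C10'=C11' geometry is kept.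

Step 10
Reactants: 15 (2E)-2-[(1R)-1-(TBS-oxy)-4-methylpent-3-en-1-yl]penta-2,4-dien-1-ol
Product: 16 tert-butyl({(2E)-2-[(1R)-1-(TBS-oxy)-4-methylpent-3-en-1-yl]penta-2,4-dien-1-yl}oxy)dimethylsilane
Conditions: TBSCl, imidazole, DMF, rt
Reagents that add atoms: tert-butyldimethylsilyl chloride, CC(C)(C)[Si](C)(C)Cl
Why: Standard silylation of the primary allylic alcohol, which also levels any 1,3-silyl migration between the two oxygens that the alkoxide of step 9 may have caused.

Step 11
Reactants: 17 4-methoxy-2-methylphenol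
Product: 18 2-bromo-4-methoxy-6-methylphenol
Conditions: NBS, CH2Cl2, 0 °C
Reagents that add atoms: N-bromosuccinimide, O=C1CCC(=O)N1Br
Why: Electrophilic aromatic bromination directed by the phenol OH to its only free ortho position (para is blocked by OMe).

Step 12
Reactants: 18 2-bromo-4-methoxy-6-methylphenol
Product: 19 1-bromo-2,5-dimethoxy-3-methylbenzene
Conditions: MeI, K2CO3, acetone, reflux
Reagents that add atoms: iodomethane, CI
Why: Williamson O-methylation gives the hydroquinone dimethyl ether that later serves as the quinone precursor.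

Step 13
Reactants: 19 1-bromo-2,5-dimethoxy-3-methylbenzene; 20 1-bromo-3-methylbut-2-ene
Product: 23 2,5-dimethoxy-1-methyl-3-(3-methylbut-2-en-1-yl)benzene, via aryllithium 21 (not isolated), via arylcopper 22 (not isolated)
Conditions: n-BuLi, THF, −78 °C; CuBr·SMe2, −78 → −40 °C; prenyl bromide, −78 → 0 °C
Reagents that add atoms: none
Why: Bromine–lithium exchange, transmetalation to copper and SN2 allylation of the arylcopper at the primary carbon of prenyl bromide attach the first prenyl unit without allylic transposition.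

Step 14
Reactants: 23 2,5-dimethoxy-1-methyl-3-(3-methylbut-2-en-1-yl)benzene
Product: 24 (2E)-4-(2,5-dimethoxy-3-methylphenyl)-2-methylbut-2-en-1-ol
Conditions: SeO2 (cat.), t-BuOOH, salicylic acid (cat.), CH2Cl2, rt; NaBH4 work-up
Reagents that add atoms: tert-butyl hydroperoxide, CC(C)(C)OO
Why: Riley allylic oxidation (ene reaction with SeO2, then [2,3]-sigmatropic shift, turned over by t-BuOOH) hydroxylates the methyl group trans to the chain and should give the E allylic alcohol.

Step 15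
Reactants: 24 (2E)-4-(2,5-dimethoxy-3-methylphenyl)-2-methylbut-2-en-1-ol
Product: 25 1-[(2E)-4-bromo-3-methylbut-2-en-1-yl]-2,5-dimethoxy-3-methylbenzene
Conditions: CBr4, PPh3, CH2Cl2, 0 °C
Reagents that add atoms: carbon tetrabromide, BrC(Br)(Br)Br
Why: Appel bromination converts the primary allylic alcohol into the bromide by SN2 at low temperature with retention of the E alkene.

Step 16
Reactants: 25 1-[(2E)-4-bromo-3-methylbut-2-en-1-yl]-2,5-dimethoxy-3-methylbenzene
Product: 27 1-[(2E)-3-methyloct-2-en-6-yn-1-yl]-2,5-dimethoxy-3-methylbenzene, via lithium acetylide 26 (not isolated)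
Conditions: propargyl bromide, n-BuLi (2 equiv per propargyl bromide), TMEDA, Et2O, −78 °C; 25, −78 → 0 °C; MeI, THF, 0 °C → rt
Reagents that add atoms: propargyl bromide, C#CCBr; iodomethane, CI
Why: 1,3-Dilithiopropyne alkylates the allylic bromide through its sp3 carbon (propargylation), and the lithium acetylide that remains is methylated in the same flask to the 2-alkyne.

Step 17
Reactants: 27 1-[(2E)-3-methyloct-2-en-6-yn-1-yl]-2,5-dimethoxy-3-methylbenzene
Product: 29 1-[(2E,6E)-7-iodo-3-methylocta-2,6-dien-1-yl]-2,5-dimethoxy-3-methylbenzene, via alkenylzirconocene 28 (not isolated)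
Conditions: Cp2Zr(H)Cl (excess), THF, rt → 40 °C; I2, 0 °C
Reagents that add atoms: iodine, II
Why: Schwartz hydrozirconation adds H and Zr syn, with zirconium settling on the less hindered methyl-bearing alkyne carbon, and iodinolysis with retention gives the (E)-2-iodoalkene (iodine trans to C5').

Step 18
Reactants: 16 tert-butyl({(2E)-2-[(1R)-1-(TBS-oxy)-4-methylpent-3-en-1-yl]penta-2,4-dien-1-yl}oxy)dimethylsilane; 29 1-[(2E,6E)-7-iodo-3-methylocta-2,6-dien-1-yl]-2,5-dimethoxy-3-methylbenzene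
Product: 31 1-[(2E,6E,10E,12R)-12-(TBS-oxy)-11-[(TBS-oxy)methyl]-3,7,15-trimethylhexadeca-2,6,10,14-tetraen-1-yl]-2,5-dimethoxy-3-methylbenzene, via alkylborane 30 (not isolated)
Conditions: 16, 9-BBN, THF, 0 °C → rt; then 29, PdCl2(dppf) (5 mol %), AsPh3, aq. Cs2CO3, DMF, rt
Reagents that add atoms: none
Why: 9-BBN should hydroborate only the monosubstituted terminal alkene of the diene with boron at C8', and B-alkyl Suzuki–Miyaura coupling with the vinyl iodide forms C7'–C8' with retention of both alkene geometries.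

Step 19
Reactants: 31 1-[(2E,6E,10E,12R)-12-(TBS-oxy)-11-[(TBS-oxy)methyl]-3,7,15-trimethylhexadeca-2,6,10,14-tetraen-1-yl]-2,5-dimethoxy-3-methylbenzene
Product: 32 1-[(2E,6E,10E,12R)-12-hydroxy-11-(hydroxymethyl)-3,7,15-trimethylhexadeca-2,6,10,14-tetraen-1-yl]-2,5-dimethoxy-3-methylbenzene
Conditions: TBAF, THF, 0 °C → rt
Reagents that add atoms: none
Why: Fluoride cleaves both silyl ethers (Si–F bond formation) under conditions that the alkenes and the aryl ethers tolerate.

Step 20
Reactants: 32 1-[(2E,6E,10E,12R)-12-hydroxy-11-(hydroxymethyl)-3,7,15-trimethylhexadeca-2,6,10,14-tetraen-1-yl]-2,5-dimethoxy-3-methylbenzene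
Product: 33 2-[(2E,6E,10E,12R)-12-hydroxy-11-(hydroxymethyl)-3,7,15-trimethylhexadeca-2,6,10,14-tetraen-1-yl]-6-methylcyclohexa-2,5-diene-1,4-dione
Conditions: CAN (2.5 equiv), MeCN/H2O, 0 °C
Reagents that add atoms: water, O
Why: Oxidative demethylation of the 1,4-dimethoxyarene with cerium(IV) (arene radical cation, ipso attack of water, loss of methanol) should give the p-quinone faster than the allylic alcohols or alkenes are oxidised.

Compound list
1 | 2-methylidenepropane-1,3-diol | C=C(CO)CO | starting material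
2 | sodium 2-(hydroxymethyl)prop-2-en-1-olate | C=C(CO)C[O-].[Na+] | intermediate (not isolated)
3 | 2-[(PMB-oxy)methyl]prop-2-en-1-ol | C=C(CO)COCc1ccc(OC)cc1 | intermediate
4 | 2-[(PMB-oxy)methyl]prop-2-enal | C=C(C=O)COCc1ccc(OC)cc1 | intermediate
5 | (3R)-2-[(PMB-oxy)methyl]hexa-1,5-dien-3-yl bis[(+)-isopinocampheyl]borinate | C=CC[C@@H](OB([C@H]1C[C@H]2C[C@@H]([C@@H]1C)C2(C)C)[C@H]1C[C@H]2C[C@@H]([C@@H]1C)C2(C)C)C(=C)COCc1ccc(OC)cc1 | intermediate (not isolated)
6 | (3R)-2-[(PMB-oxy)methyl]hexa-1,5-dien-3-ol | C=CC[C@@H](O)C(=C)COCc1ccc(OC)cc1 | intermediate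
7 | (3R)-2-[(PMB-oxy)methyl]-6-methylhepta-1,5-dien-3-ol | CC(C)=CC[C@@H](O)C(=C)COCc1ccc(OC)cc1 | intermediate
8 | tert-butyl{[(3R)-2-[(PMB-oxy)methyl]-6-methylhepta-1,5-dien-3-yl]oxy}dimethylsilane | CC(C)=CC[C@@H](O[Si](C)(C)C(C)(C)C)C(=C)COCc1ccc(OC)cc1 | intermediate
9 | (3R)-3-(TBS-oxy)-6-methyl-2-methylidenehept-5-en-1-ol | CC(C)=CC[C@@H](O[Si](C)(C)C(C)(C)C)C(=C)CO | intermediate
10 | prop-2-ene-1-sulfonyl chloride | C=CCS(=O)(=O)Cl | starting material
11 | (3R)-3-(TBS-oxy)-6-methyl-2-methylidenehept-5-en-1-yl prop-2-ene-1-sulfonate | CC(C)=CC[C@@H](O[Si](C)(C)C(C)(C)C)C(=C)COS(=O)(=O)CC=C | intermediate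
12 | 5-[(1R)-1-(TBS-oxy)-4-methylpent-3-en-1-yl]-3,6-dihydro-1,2-oxathiine 2,2-dioxide | CC(C)=CC[C@@H](O[Si](C)(C)C(C)(C)C)C1=CCS(=O)(=O)OC1 | intermediate
13 | 3-lithio derivative of sultone 12 (lithium at C9') | CC(C)=CC[C@@H](O[Si](C)(C)C(C)(C)C)C1=CC([Li])S(=O)(=O)OC1 | intermediate (not isolated)
14 | 3-[(chloromagnesio)methyl] derivative of sultone 12 | CC(C)=CC[C@@H](O[Si](C)(C)C(C)(C)C)C1=CC(C[Mg]Cl)S(=O)(=O)OC1 | intermediate (not isolated)
15 | (2E)-2-[(1R)-1-(TBS-oxy)-4-methylpent-3-en-1-yl]penta-2,4-dien-1-ol | CC(C)=CC[C@@H](O[Si](C)(C)C(C)(C)C)/C(CO)=C/C=C | intermediate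
16 | tert-butyl({(2E)-2-[(1R)-1-(TBS-oxy)-4-methylpent-3-en-1-yl]penta-2,4-dien-1-yl}oxy)dimethylsilane | CC(C)=CC[C@@H](O[Si](C)(C)C(C)(C)C)/C(CO[Si](C)(C)C(C)(C)C)=C/C=C | intermediate
17 | 4-methoxy-2-methylphenol | COc1ccc(O)c(C)c1 | starting material
18 | 2-bromo-4-methoxy-6-methylphenol | COc1cc(C)c(O)c(Br)c1 | intermediate
19 | 1-bromo-2,5-dimethoxy-3-methylbenzene | COc1cc(C)c(OC)c(Br)c1 | intermediate
20 | 1-bromo-3-methylbut-2-ene (prenyl bromide) | CC(C)=CCBr | starting material
21 | (2,5-dimethoxy-3-methylphenyl)lithium | COc1cc(C)c(OC)c([Li])c1 | intermediate (not isolated)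
22 | (2,5-dimethoxy-3-methylphenyl)copper | COc1cc(C)c(OC)c([Cu])c1 | intermediate (not isolated)
23 | 2,5-dimethoxy-1-methyl-3-(3-methylbut-2-en-1-yl)benzene | COc1cc(C)c(OC)c(CC=C(C)C)c1 | intermediate
24 | (2E)-4-(2,5-dimethoxy-3-methylphenyl)-2-methylbut-2-en-1-ol | COc1cc(C)c(OC)c(C/C=C(\C)CO)c1 | intermediate
25 | 1-[(2E)-4-bromo-3-methylbut-2-en-1-yl]-2,5-dimethoxy-3-methylbenzene | COc1cc(C)c(OC)c(C/C=C(\C)CBr)c1 | intermediate
26 | [(5E)-7-(2,5-dimethoxy-3-methylphenyl)-5-methylhept-5-en-1-yn-1-yl]lithium | COc1cc(C)c(OC)c(C/C=C(\C)CCC#C[Li])c1 | intermediate (not isolated)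
27 | 1-[(2E)-3-methyloct-2-en-6-yn-1-yl]-2,5-dimethoxy-3-methylbenzene | COc1cc(C)c(OC)c(C/C=C(\C)CCC#CC)c1 | intermediate
28 | chlorobis(cyclopentadienyl)[(2E,6E)-8-(2,5-dimethoxy-3-methylphenyl)-6-methylocta-2,6-dien-2-yl]zirconium | COc1cc(C)c(OC)c(C/C=C(\C)CC/C=C(\C)[Zr](Cl)(C2C=CC=C2)C2C=CC=C2)c1 | intermediate (not isolated)
29 | 1-[(2E,6E)-7-iodo-3-methylocta-2,6-dien-1-yl]-2,5-dimethoxy-3-methylbenzene | COc1cc(C)c(OC)c(C/C=C(\C)CC/C=C(\C)I)c1 | intermediate
30 | 9-[(3E,5R)-5-(TBS-oxy)-4-[(TBS-oxy)methyl]-8-methylnona-3,7-dien-1-yl]-9-borabicyclo[3.3.1]nonane | CC(C)=CC[C@@H](O[Si](C)(C)C(C)(C)C)/C(CO[Si](C)(C)C(C)(C)C)=C/CCB1C2CCCC1CCC2 | intermediate (not isolated)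
31 | 1-[(2E,6E,10E,12R)-12-(TBS-oxy)-11-[(TBS-oxy)methyl]-3,7,15-trimethylhexadeca-2,6,10,14-tetraen-1-yl]-2,5-dimethoxy-3-methylbenzene | CC(C)=CC[C@@H](O[Si](C)(C)C(C)(C)C)/C(CO[Si](C)(C)C(C)(C)C)=C/CC/C(C)=C/CC/C(C)=C/Cc1cc(OC)cc(C)c1OC | intermediate
32 | 1-[(2E,6E,10E,12R)-12-hydroxy-11-(hydroxymethyl)-3,7,15-trimethylhexadeca-2,6,10,14-tetraen-1-yl]-2,5-dimethoxy-3-methylbenzene | CC(C)=CC[C@@H](O)/C(CO)=C/CC/C(C)=C/CC/C(C)=C/Cc1cc(OC)cc(C)c1OC | intermediate
33 | 2-[(2E,6E,10E,12R)-12-hydroxy-11-(hydroxymethyl)-3,7,15-trimethylhexadeca-2,6,10,14-tetraen-1-yl]-6-methylcyclohexa-2,5-diene-1,4-dione (CNP0201434.1) | CC(C)=CC[C@@H](O)/C(=C/CC/C(C)=C/CC/C(C)=C/CC1=CC(=O)C=C(C)C1=O)CO | target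

Total step count: 20. Longest linear sequence: 13 steps (steps 1–10, then 18–20, from diol 1); the aryl branch (steps 11–17) joins at step 18.

Steps most likely to fail

Step 9. The lithiated sultone may open by vinylogous loss of the sulfonate oxygen, or the thermally fragile carbenoid may decay, before the two have met. Fallback from 12, returning at 16: the carbanion is formed as before and captured at once at −78 °C with (trimethylsilyl)methyl triflate, a stable and fast electrophile, to give 3-[(trimethylsilyl)methyl]-5-[(1R)-1-(TBS-oxy)-4-methylpent-3-en-1-yl]-3,6-dihydro-1,2-oxathiine 2,2-dioxide F1. TBAF in THF then triggers a Peterson-type β-elimination of silicon and the sulfonyl group (loss of SO2) and also removes the silyl ether, giving (2E)-2-[(1R)-1-hydroxy-4-methylpent-3-en-1-yl]penta-2,4-dien-1-ol F2. Twofold silylation (TBSCl, imidazole, DMF) gives 16.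

Step 18. Transmetalation to palladium at the hindered 2-iodoalkene may be slow, so that the alkylborane is lost to protodeboronation or β-hydride elimination. Fallback from 16, returning at 31: hydroboration with 9-BBN as before (alkylborane 30) is followed by oxidative work-up (NaOH, H2O2) to give (3E,5R)-5-(TBS-oxy)-4-[(TBS-oxy)methyl]-8-methylnona-3,7-dien-1-ol F3. Iodination (I2, PPh3, imidazole) gives (3E,5R)-1-iodo-5-(TBS-oxy)-4-[(TBS-oxy)methyl]-8-methylnona-3,7-diene F4, and zinc insertion (Zn, LiCl, THF) gives [(3E,5R)-5-(TBS-oxy)-4-[(TBS-oxy)methyl]-8-methylnona-3,7-dien-1-yl]zinc iodide F5. Negishi coupling of F5 with 29 [Pd(PPh3)4, THF] gives 31.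

Step 16. The ambident dianion may react through its allenyl terminus or at the γ-carbon of the allylic bromide, and capture of the acetylide by MeI may be incomplete. Fallback from 25, returning at 27: alkylation with lithiated 1-(trimethylsilyl)propyne (n-BuLi, THF, −78 °C), whose silyl group steers attack to the propargylic carbon, gives 1-[(2E)-3-methyl-7-(trimethylsilyl)hept-2-en-6-yn-1-yl]-2,5-dimethoxy-3-methylbenzene F6. K2CO3 in MeOH gives 1-[(2E)-3-methylhept-2-en-6-yn-1-yl]-2,5-dimethoxy-3-methylbenzene F7, and n-BuLi then MeI gives 27.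

Further compounds
F1 | step 9 | 3-[(trimethylsilyl)methyl]-5-[(1R)-1-(TBS-oxy)-4-methylpent-3-en-1-yl]-3,6-dihydro-1,2-oxathiine 2,2-dioxide | CC(C)=CC[C@@H](O[Si](C)(C)C(C)(C)C)C1=CC(C[Si](C)(C)C)S(=O)(=O)OC1
F2 | step 9 | (2E)-2-[(1R)-1-hydroxy-4-methylpent-3-en-1-yl]penta-2,4-dien-1-ol | CC(C)=CC[C@@H](O)/C(CO)=C/C=C
F3 | step 18 | (3E,5R)-5-(TBS-oxy)-4-[(TBS-oxy)methyl]-8-methylnona-3,7-dien-1-ol | CC(C)=CC[C@@H](O[Si](C)(C)C(C)(C)C)/C(CO[Si](C)(C)C(C)(C)C)=C/CCO
F4 | step 18 | (3E,5R)-1-iodo-5-(TBS-oxy)-4-[(TBS-oxy)methyl]-8-methylnona-3,7-diene | CC(C)=CC[C@@H](O[Si](C)(C)C(C)(C)C)/C(CO[Si](C)(C)C(C)(C)C)=C/CCI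
F5 | step 18 | [(3E,5R)-5-(TBS-oxy)-4-[(TBS-oxy)methyl]-8-methylnona-3,7-dien-1-yl]zinc iodide | CC(C)=CC[C@@H](O[Si](C)(C)C(C)(C)C)/C(CO[Si](C)(C)C(C)(C)C)=C/CC[Zn]I
F6 | step 16 | 1-[(2E)-3-methyl-7-(trimethylsilyl)hept-2-en-6-yn-1-yl]-2,5-dimethoxy-3-methylbenzene | COc1cc(C)c(OC)c(C/C=C(\C)CCC#C[Si](C)(C)C)c1
F7 | step 16 | 1-[(2E)-3-methylhept-2-en-6-yn-1-yl]-2,5-dimethoxy-3-methylbenzene | COc1cc(C)c(OC)c(C/C=C(\C)CCC#C)c1
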